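All runs are simulated with constants of no real substance; the scatter is artificial.

The easy step first: every flask holds X at 20 mM, and to become D, the tetra adduct, each X must take up 4 Q, so D comes at the end of a chain of additions.

| flask | X | Q | remark | time |
|---|---|---|---|---|
| south-east | 20 mM | 110 mM | run made earlier |  |
| north-west | 20 mM | 850 mM | run made earlier |  |
| theta | 20 mM | 80.0 mM |  | 5.0 h |
| eta | 20 mM | 150 mM |  | 5.0 h |
| gamma | 20 mM | 300 mM |  | 5.0 h |
| epsilon | 20 mM | 600 mM |  | 5.0 h |

| south-east: time / h | south-east: D / % | north-west: time / h | north-west: D / % |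
|---|---|---|---|
| 0.667 | 0 | 0.667 | 0.9 |
| 1.33 | 0 | 1.33 | 2.4 |
| 2.00 | 0 | 2.00 | 4.9 |
| 2.50 | 0 | 2.50 | 5.8 |

(standard deviation of a reading: 0.5 percentage points)

* amount of D at the end, in percent of the X charged for theta, eta, gamma, epsilon, in this order
* the shape of the row from first to last (rises, then falls / rises all the way / falls all the way / hardly changes / falls, then rises)

- "hardly changes" means that all values lie within two and a half points (for a concentration: within two and a half percent of the largest)

1. Time. By hand, a chain gives its last member late, and the north-west run shows this, with D at 0.9% after 0.667 h and 5.8% after 2.50 h.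

2. [Q]. I assume that each addition runs in proportion to [Q] and freeze [Q] at its charge, which is the pseudo-first-order picture. Raising [Q] by some factor then shortens each time constant by that factor, which is the same as stretching the time by it.

3. So I carry one number, the dose, the charged [Q] multiplied by the time, which for theta is 400 mM·h. In north-west the freeze is safe, because X going wholly to D would use 80.0 mM, far less than the charge, but in theta that use equals the charge, so there the freeze is a bet.

4. The earlier runs become one curve in dose. South-east reads 0% at 275 mM·h, and the north-west readings, taken in order, stand at 567 mM·h, 1130 mM·h, 1700 mM·h and 2120 mM·h.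

5. My reckoning follows from where each dose falls on that curve. Theta lies under 0.9%, eta at 750 mM·h lies between 0.9% and 2.4%, and gamma at 1500 mM·h lies between 2.4% and 4.9%. Epsilon at 3000 mM·h stands beyond the last reading, so I expect about 5.8% or above, and the row rises.

The forecast, which gives a number where I hold a floor, says 0.2%, 0.8%, 2.8% and 9%, shape rises all the way, on “two effective slow steps, each first order in Q”.

    Q + E → G (k = 0.0250 M⁻¹ min⁻¹)
    Q + G → D (k = 0.0380 M⁻¹ min⁻¹)
    Q + J → E (k = 0.0260 M⁻¹ min⁻¹)
    Q + D → Z (k = 0.0870 M⁻¹ min⁻¹)
    X + Q → J (k = 0.0140 M⁻¹ min⁻¹)
    2 X → L (k = 8.90 × 10⁻⁵ M⁻¹ min⁻¹)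

The flask gives 0.171%, 1.04%, 4.09% and 5.29%, shape rises all the way: the first three lie inside my brackets, and epsilon lies a little under the reading of 5.8%. Q stands at 91% of its charge in theta and 89% in epsilon, and gamma at 2.50 h has the dose of eta at the end, 750 mM·h, with D 1.11% against 1.04% and X 54.0% against 54.8%. In theta, the half-life of X by the step to J alone, 10 h, is longer than the 5.0 h run, which in dose is 825 mM·h against 400 mM·h. Theta ends with X at 72.5%, J at 20.4% and D at 0.171%.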